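Set the two earlier runs side by side: the south-west run carries 1.50 times the substrate of the north run, yet at 20.0 min its substrate reads 56.9 % against 56.5 %, within the scatter of 0.5 percentage points.

| flask | substrate | partner | remark | time |
|---|---|---|---|---|
| north | 0.050 M (fed, over 30 min) | 0.12 M | run made earlier; the fed solution adds 0.20 times the starting volume |  |
| south-west | 0.075 M (fed, over 30 min) | 0.12 M | run made earlier; the fed solution adds 0.20 times the starting volume |  |
| flask | 0.10 M (fed, over 30 min) | 0.120 M | the fed solution adds 0.20 times the starting volume | 30 min |

- north (time / min: target / %, open intermediate / %, substrate / %): 1.50: 0.1, 1.3, 5.7; 5.00: 0.8, 0.6, 15.7; 8.00: 1.1, 1.2, 24.9; 12.0: 2.5, 1.5, 36.3; 20.0: 4.0, 5.9, 56.5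
- south-west (time / min: target / %, open intermediate / %, substrate / %): 1.50: 0, 0, 4.9; 5.00: 0.7, 0.5, 15.9; 8.00: 1.4, 1.3, 24.8; 12.0: 1.5, 2.7, 35.0; 20.0: 5.0, 5.8, 56.9

(each reading ± 0.5 percentage points)

- charges are per starting volume, the dose included; the dosed solution carries all of it
- percentages count the whole charge, also what has not yet gone in

- the species that holds most of what was charged as substrate, at 30 min (substrate / open intermediate / target)
- the largest share itself, whichever of these holds it, in percent of the substrate charged

Equal percentages from unequal charges suggest a loss proportional to the substrate present, so how large is that loss? At 20.0 min the two runs show on average 10.4 % as target plus open intermediate. Substrate climbed nearly straight from nothing, so I take its mean over that time as 28.3 %. Read off these scattered readings, that gives 0.0183 min⁻¹ as the loss constant, the fraction of the substrate present that reacts each minute, a first-order rate constant.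

Does the dose outrun this loss? The half-life this implies, 38.0 min, is longer than the dosing time of 30 min. Substrate dosed steadily and lost at this constant stands at the end of the dose at (1 − exp(−kt))/(kt) of the charge, which is 77.0 %. I carry this to the flask at 0.10 M on the strength of the first comparison, with partner unchanged. The other two species then share 23.0 %, so substrate holds the largest share.

The forecast, slightly above my figure, names substrate at 78 %: “Substrate clearly dominates.”

The flask gives substrate at 77.3 %, with open intermediate at 15.2 % and target at 7.52 %.

    substrate → open intermediate (k = 3.00 × 10⁻⁴ s⁻¹)
    partner → second intermediate (k = 0.00370 s⁻¹)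
    open intermediate + second intermediate ⇌ target (K = 16.0 L mol⁻¹, k = 0.390 L mol⁻¹ s⁻¹)
    2 second intermediate → homo product (k = 0.00650 L mol⁻¹ s⁻¹)

In the flask, partner has a half-life of 3.1 min by its own step at 3.12 min, against 39 min for substrate by its step. Partner is down to 0.128 % of its charge at 30 min, while the substrate step, which takes no partner, continues. With the dose over, the loss constant read off the earlier runs reckons 77.3 % down by exp(−kt) to 31.0 % at 80 min, and the same flask read then holds 31.4 %.

The numbers in the tables were generated by integration with made-up constants, and the scatter is random.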